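**Retrosynthetic overview**
1. Target ⇒ hydrogenation of a mid-chain olefin ⇒ Julia–Kocienski union of a phthalide aldehyde (C3–CH2CH2CHO) with a spiroketal phenyltetrazolyl sulfone (spiroketal C2–(CH2)3–SO2PT).
2. Fragment A (phthalide aldehyde) ⇒ Lemieux–Johnson cleavage of an (R)-3-butenylphthalide ⇒ Br/Li exchange and acylation on a benzylic carbamate (lactone ring closed here) ⇒ (R)-carbinol from asymmetric transfer hydrogenation of an aryl pentenyl ketone ⇒ resorcinol, pent-4-enoyl chloride, diethylcarbamoyl chloride.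
3. Fragment B (spiroketal sulfone) ⇒ Mitsunobu/oxidation of a spiroketal propanol ⇒ acid hydrolysis and double cyclisation of a bis-alkylated acetone dimethylhydrazone ⇒ acetone dimethylhydrazone, (R)-propylene oxide and an (R)-epoxide from pent-4-en-1-ol (hydrolytic kinetic resolution).
4. Ring order: benzene ring from resorcinol; lactone ring in fragment A; both tetrahydrofuran rings of the spiroketal closed together in fragment B; the two fragments are joined afterwards.

Assumption: the spiro carbon of a [4.4] spiroketal cannot be set kinetically with useful selectivity, so it is formed under equilibrating acid, the wanted epimer is taken by separation and the other is returned to the acid.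

**Fragment A**

Step 1
Reactants: 1 resorcinol
Product: 3 1,3-dimethoxybenzene, via 3-methoxyphenol 2 (not isolated)
Conditions: Me2SO4 (2.5 equiv), K2CO3 (3 equiv), acetone, reflux, 12 h
Reagents that add atoms: dimethyl sulfate, COS(=O)(=O)OC
Why: Double Williamson O-methylation of the phenoxide is a standard high-yielding etherification and no stereocentre is involved.

Step 2
Reactants: 3 1,3-dimethoxybenzene
Product: 5 1-bromo-3,5-dimethoxybenzene, via pinacol arylboronate 4 (not isolated)
Conditions: [Ir(OMe)(cod)]2 (1 mol %), dtbpy (2 mol %), B2pin2 (0.6 equiv), THF, 80 °C, 16 h; evaporate; then CuBr2 (3 equiv), MeOH/H2O (1:1), 80 °C, 8 h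
Reagents that add atoms: copper dibromide, [Cu+2].[Br-].[Br-]
Why: Sterically controlled C–H borylation with [Ir(OMe)(cod)]2/dtbpy goes to the only ring position not ortho to a methoxy group, and bromodeboronation with CuBr2 then exchanges C–B for C–Br, giving the meta pattern that electrophilic bromination cannot give.

Step 3
Reactants: 5 1-bromo-3,5-dimethoxybenzene; 6 pent-4-enoyl chloride
Product: 8 1-(3,5-dimethoxyphenyl)pent-4-en-1-one, via aryl Grignard reagent 7 (not isolated)
Conditions: Mg, THF, 50 °C; then added to 6 (1.1 equiv), Fe(acac)3 (3 mol %), THF, −78 °C, 15 min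
Reagents that add atoms: none
Why: Fe(acac)3-catalysed acylation of an aryl Grignard reagent with an acid chloride is much faster than addition to the ketone formed and tolerates the terminal alkene, so the aryl ketone is obtained without over-addition.

Step 4
Reactants: 8 1-(3,5-dimethoxyphenyl)pent-4-en-1-one
Product: 9 (R)-1-(3,5-dimethoxyphenyl)pent-4-en-1-ol
Conditions: RuCl[(R,R)-TsDPEN](p-cymene) (1 mol %), HCO2H/Et3N (5:2), 30 °C, 24 h
Reagents that add atoms: none
Why: Noyori–Ikariya asymmetric transfer hydrogenation delivers hydride to one face of the aryl alkyl ketone through its six-membered CH/π-organised transition state, the (R,R)-catalyst giving the (R)-benzylic alcohol (same sense as acetophenone) while the isolated alkene is left alone.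

Step 5
Reactants: 9 (R)-1-(3,5-dimethoxyphenyl)pent-4-en-1-ol; 10 diethylcarbamoyl chloride
Product: 12 (R)-1-(3,5-dimethoxyphenyl)pent-4-en-1-yl diethylcarbamate, via sodium alkoxide 11 (not isolated)
Conditions: NaH (1.5 equiv), THF, 0 °C; then 10 (1.5 equiv), rt to 50 °C
Reagents that add atoms: none
Why: O-acylation of the alkoxide by the carbamoyl chloride brings in the future lactone carbonyl without touching the C–O stereocentre and caps the hydroxyl so that it cannot take part in bromoetherification of the pentenyl chain in the next step.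

Step 6
Reactants: 12 (R)-1-(3,5-dimethoxyphenyl)pent-4-en-1-yl diethylcarbamate
Product: 13 (R)-1-(2-bromo-3,5-dimethoxyphenyl)pent-4-en-1-yl diethylcarbamate
Conditions: NBS (1.05 equiv), MeCN, 0 °C to rt, dark
Reagents that add atoms: N-bromosuccinimide, O=C1CCC(=O)N1Br
Why: Electrophilic aromatic bromination of the doubly activated ring occurs ortho to one methoxy and para to the other (position 2, position 4 being flanked by two methoxy groups) far faster than NBS attacks the unactivated alkene in dry acetonitrile.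

Step 7
Reactants: 13 (R)-1-(2-bromo-3,5-dimethoxyphenyl)pent-4-en-1-yl diethylcarbamate
Product: 15 (R)-3-(but-3-en-1-yl)-5,7-dimethoxyisobenzofuran-1(3H)-one, via aryllithium 14 (not isolated)
Conditions: t-BuLi (2.1 equiv), THF, −78 °C, 30 min, then to 0 °C; 1 M aq HCl quench
Reagents that add atoms: none
Why: Bromine–lithium exchange outruns benzylic deprotonation and the aryllithium acylates itself on the neighbouring carbamate carbonyl (Parham-type cyclisation, anionic carbamoyl transfer) with loss of diethylamide to close the lactone, the stereocentre being retained because its C–O bond is never broken.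

Step 8
Reactants: 15 (R)-3-(but-3-en-1-yl)-5,7-dimethoxyisobenzofuran-1(3H)-one
Product: 17 3-[(1R)-4,6-dimethoxy-3-oxo-1,3-dihydroisobenzofuran-1-yl]propanal, via vicinal diol 16 (not isolated)
Conditions: OsO4 (2 mol %), NaIO4 (4 equiv), 2,6-lutidine (2 equiv), dioxane/H2O (3:1), rt
Reagents that add atoms: osmium tetroxide, O=[Os](=O)(=O)=O; sodium periodate, [Na+].[O-]I(=O)(=O)=O
Why: Lemieux–Johnson oxidation dihydroxylates the terminal alkene and cleaves the diol in the same flask to the aldehyde under near-neutral conditions that leave the lactone and its stereocentre untouched.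

**Fragment B**

Step 9
Reactants: 18 pent-4-en-1-ol
Product: 19 tert-butyldimethyl(pent-4-en-1-yloxy)silane
Conditions: TBSCl (1.1 equiv), imidazole (2 equiv), DMF, 0 °C to rt
Reagents that add atoms: tert-butyldimethylsilyl chloride, CC(C)(C)[Si](C)(C)Cl
Why: Imidazole-promoted silylation of a primary alcohol is reliable and gives an ether that survives peracid and organolithium chemistry but falls off in the later acid step.

Step 10
Reactants: 19 tert-butyldimethyl(pent-4-en-1-yloxy)silane
Product: 20 rac-tert-butyldimethyl[3-(oxiran-2-yl)propoxy]silane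
Conditions: mCPBA (1.2 equiv), CH2Cl2, 0 °C to rt
Reagents that add atoms: meta-chloroperoxybenzoic acid, OOC(=O)c1cccc(Cl)c1
Why: Prilezhaev epoxidation of a monosubstituted alkene proceeds cleanly and gives the racemic terminal epoxide needed for resolution.

Step 11
Reactants: 20 rac-tert-butyldimethyl[3-(oxiran-2-yl)propoxy]silane
Product: 21 (R)-tert-butyldimethyl[3-(oxiran-2-yl)propoxy]silane
Conditions: (R,R)-(salen)Co(OAc) (0.5 mol %; salen = N,N'-bis(3,5-di-tert-butylsalicylidene)-1,2-cyclohexanediamine dianion), H2O (0.55 equiv), THF (minimal), 0 °C to rt, 16 h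
Reagents that add atoms: none
Why: In the Jacobsen hydrolytic kinetic resolution the (R,R)-(salen)Co(OAc) complex (trivalent cobalt) hydrolyses the (S)-epoxide selectively, so the (R)-epoxide is recovered in >99% ee (at most half of the material) and fixes the later C2 centre of the spiroketal.

Step 12
Reactants: 22 acetone N,N-dimethylhydrazone; 23 (R)-2-methyloxirane
Product: 26 (R)-1,1-dimethyl-2-{5-[(triethylsilyl)oxy]hexan-2-ylidene}hydrazine, via lithium azaenolate 24 (not isolated), via lithium alkoxide 25 (not isolated)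
Conditions: n-BuLi (1.05 equiv), THF, −78 to 0 °C; 23 (1.05 equiv), −78 °C to rt; then Et3SiCl (1.2 equiv), 0 °C
Reagents that add atoms: chlorotriethylsilane, CC[Si](Cl)(CC)CC
Why: In this Corey–Enders hydrazone alkylation the lithiated hydrazone opens the epoxide by SN2 at its CH2 terminus, so the (R)-carbinol centre comes unchanged from the chiral pool, and the alkoxide is capped in the same flask as its silyl ether.

Step 13
Reactants: 26 (R)-1,1-dimethyl-2-{5-[(triethylsilyl)oxy]hexan-2-ylidene}hydrazine; 21 (R)-tert-butyldimethyl[3-(oxiran-2-yl)propoxy]silane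
Product: 28 (4S,10R)-1-[(tert-butyldimethylsilyl)oxy]-7-(2,2-dimethylhydrazinylidene)-10-[(triethylsilyl)oxy]undecan-4-ol, via lithium azaenolate 27 (not isolated)
Conditions: 26 (1.1 equiv), n-BuLi (1.1 equiv), THF, −78 to 0 °C; then 21 (1.0 equiv), 0 °C to rt, 12 h; H2O
Reagents that add atoms: none
Why: In the second Corey–Enders alkylation kinetic deprotonation takes place at the remaining methyl group and the azaenolate opens the terminal epoxide at CH2, so the carbinol configuration from the kinetic resolution is carried over unchanged (the descriptor reads S only because of CIP priorities).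

Step 14
Reactants: 28 (4S,10R)-1-[(tert-butyldimethylsilyl)oxy]-7-(2,2-dimethylhydrazinylidene)-10-[(triethylsilyl)oxy]undecan-4-ol
Product: 30 3-[(2R,5S,7R)-7-methyl-1,6-dioxaspiro[4.4]nonan-2-yl]propan-1-ol, via keto-triol 29 (not isolated)
Conditions: 2 M aq HCl/THF (1:3), rt, 12 h; NaHCO3; preparative HPLC on silica; the co-formed spiro epimer is returned to the same acid and separated again
Reagents that add atoms: none
Why: Aqueous acid hydrolyses the hydrazone and both silyl ethers and the liberated γ,γ'-dihydroxy ketone closes both tetrahydrofuran rings by thermodynamic spiroketalisation without touching C2 or C7, while the spiro carbon forms under equilibrium with little bias in a [4.4] system, so the (5S) epimer (both substituents anti to the oxygen of the other ring) is separated from about an equal amount of its spiro epimer, which is re-equilibrated.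

Step 15
Reactants: 30 3-[(2R,5S,7R)-7-methyl-1,6-dioxaspiro[4.4]nonan-2-yl]propan-1-ol
Product: 31 5-({3-[(2S,5S,7R)-7-methyl-1,6-dioxaspiro[4.4]nonan-2-yl]propyl}sulfanyl)-1-phenyl-1H-tetrazole
Conditions: 1-phenyl-1H-tetrazole-5-thiol (1.3 equiv), PPh3 (1.3 equiv), DIAD (1.3 equiv), THF, 0 °C to rt
Reagents that add atoms: 1-phenyl-1H-tetrazole-5-thiol, Sc1nnnn1-c1ccccc1
Why: Mitsunobu thioetherification of a primary alcohol with the acidic tetrazole thiol is fast and essentially neutral, so the spiroketal is not epimerised (C2 reads S from here on only because sulfur raises the CIP rank of the side chain).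

Step 16
Reactants: 31 5-({3-[(2S,5S,7R)-7-methyl-1,6-dioxaspiro[4.4]nonan-2-yl]propyl}sulfanyl)-1-phenyl-1H-tetrazole
Product: 33 5-({3-[(2S,5S,7R)-7-methyl-1,6-dioxaspiro[4.4]nonan-2-yl]propyl}sulfonyl)-1-phenyl-1H-tetrazole, via sulfoxide 32 (not isolated)
Conditions: mCPBA (3 equiv), NaHCO3 (5 equiv), CH2Cl2, 0 °C to rt, 16 h
Reagents that add atoms: meta-chloroperoxybenzoic acid, OOC(=O)c1cccc(Cl)c1
Why: Stepwise sulfide oxidation by the peracid stops cleanly at the sulfone, and the bicarbonate buffer keeps the medium non-acidic so the spiro centre is not scrambled.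

**Coupling and completion**

Step 17
Reactants: 33 5-({3-[(2S,5S,7R)-7-methyl-1,6-dioxaspiro[4.4]nonan-2-yl]propyl}sulfonyl)-1-phenyl-1H-tetrazole; 17 3-[(1R)-4,6-dimethoxy-3-oxo-1,3-dihydroisobenzofuran-1-yl]propanal
Product: 35 (3R)-5,7-dimethoxy-3-{(3E)-6-[(2R,5S,7R)-7-methyl-1,6-dioxaspiro[4.4]nonan-2-yl]hex-3-en-1-yl}isobenzofuran-1(3H)-one, via potassium sulfonyl carbanion 34 (not isolated)
Conditions: 33 (1.15 equiv), KN(SiMe3)2 (1.05 equiv), DME, −78 °C, 30 min; then 17 (1.0 equiv), −78 °C to rt; H2O
Reagents that add atoms: none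
Why: In the Julia–Kocienski olefination the pre-formed sulfonyl carbanion adds to the aldehyde at −78 °C faster than it deprotonates the lactone, and Smiles rearrangement with loss of SO2 and the tetrazolone gives the alkene (mainly E, any Z isomer converging in the next step), joining the phthalide and spiroketal halves without touching a stereocentre.

Step 18
Reactants: 35 (3R)-5,7-dimethoxy-3-{(3E)-6-[(2R,5S,7R)-7-methyl-1,6-dioxaspiro[4.4]nonan-2-yl]hex-3-en-1-yl}isobenzofuran-1(3H)-one
Product: 36 (3R)-5,7-dimethoxy-3-{6-[(2R,5S,7R)-7-methyl-1,6-dioxaspiro[4.4]nonan-2-yl]hexyl}isobenzofuran-1(3H)-one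
Conditions: H2 (1 atm), PtO2 (5 mol %), K2CO3 (solid, trace), THF, rt
Reagents that add atoms: none
Why: Hydrogenation over PtO2 saturates the isolated disubstituted alkene, and the carbonate keeps the medium acid-free so that neither the spiro centre equilibrates nor the benzylic lactone C–O bond is cleaved.

**Compound list**
1 | resorcinol (benzene-1,3-diol) | Oc1cccc(O)c1 | starting material
2 | 3-methoxyphenol | COc1cccc(O)c1 | intermediate (not isolated)
3 | 1,3-dimethoxybenzene | COc1cccc(OC)c1 | intermediate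
4 | 2-(3,5-dimethoxyphenyl)-4,4,5,5-tetramethyl-1,3,2-dioxaborolane | COc1cc(OC)cc(c1)B1OC(C)(C)C(C)(C)O1 | intermediate (not isolated)
5 | 1-bromo-3,5-dimethoxybenzene | COc1cc(Br)cc(OC)c1 | intermediate
6 | pent-4-enoyl chloride | C=CCCC(Cl)=O | starting material
7 | 3,5-dimethoxyphenylmagnesium bromide | COc1cc(OC)cc([Mg]Br)c1 | intermediate (not isolated)
8 | 1-(3,5-dimethoxyphenyl)pent-4-en-1-one | COc1cc(OC)cc(c1)C(=O)CCC=C | intermediate
9 | (R)-1-(3,5-dimethoxyphenyl)pent-4-en-1-ol | COc1cc(OC)cc(c1)[C@@H](CCC=C)O | intermediate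
10 | diethylcarbamoyl chloride | CCN(CC)C(Cl)=O | starting material
11 | sodium (R)-1-(3,5-dimethoxyphenyl)pent-4-en-1-olate | COc1cc(OC)cc(c1)[C@@H](CCC=C)[O-].[Na+] | intermediate (not isolated)
12 | (R)-1-(3,5-dimethoxyphenyl)pent-4-en-1-yl diethylcarbamate | COc1cc(OC)cc(c1)[C@@H](CCC=C)OC(=O)N(CC)CC | intermediate
13 | (R)-1-(2-bromo-3,5-dimethoxyphenyl)pent-4-en-1-yl diethylcarbamate | COc1cc(OC)c(Br)c(c1)[C@@H](CCC=C)OC(=O)N(CC)CC | intermediate
14 | (R)-1-(2-lithio-3,5-dimethoxyphenyl)pent-4-en-1-yl diethylcarbamate | COc1cc(OC)c([Li])c(c1)[C@@H](CCC=C)OC(=O)N(CC)CC | intermediate (not isolated)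
15 | (R)-3-(but-3-en-1-yl)-5,7-dimethoxyisobenzofuran-1(3H)-one | COc1cc(OC)c2c(c1)[C@@H](CCC=C)OC2=O | intermediate
16 | (3R)-3-(3,4-dihydroxybutyl)-5,7-dimethoxyisobenzofuran-1(3H)-one (both epimers at the new carbinol) | COc1cc(OC)c2c(c1)[C@@H](CCC(O)CO)OC2=O | intermediate (not isolated)
17 | 3-[(1R)-4,6-dimethoxy-3-oxo-1,3-dihydroisobenzofuran-1-yl]propanal | COc1cc(OC)c2c(c1)[C@@H](CCC=O)OC2=O | intermediate
18 | pent-4-en-1-ol | C=CCCCO | starting material
19 | tert-butyldimethyl(pent-4-en-1-yloxy)silane | C=CCCCO[Si](C)(C)C(C)(C)C | intermediate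
20 | rac-tert-butyldimethyl[3-(oxiran-2-yl)propoxy]silane | CC(C)(C)[Si](C)(C)OCCCC1CO1 | intermediate
21 | (R)-tert-butyldimethyl[3-(oxiran-2-yl)propoxy]silane | CC(C)(C)[Si](C)(C)OCCC[C@@H]1CO1 | intermediate
22 | acetone N,N-dimethylhydrazone | CC(C)=NN(C)C | starting material
23 | (R)-2-methyloxirane | C[C@@H]1CO1 | starting material
24 | lithium azaenolate of acetone N,N-dimethylhydrazone | [Li]CC(C)=NN(C)C | intermediate (not isolated)
25 | lithium (R)-5-(2,2-dimethylhydrazinylidene)hexan-2-olate | CC(CC[C@@H](C)O[Li])=NN(C)C | intermediate (not isolated)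
26 | (R)-1,1-dimethyl-2-{5-[(triethylsilyl)oxy]hexan-2-ylidene}hydrazine | CC(CC[C@@H](C)O[Si](CC)(CC)CC)=NN(C)C | intermediate
27 | lithium azaenolate of 26 (lithiated at the methyl carbon) | [Li]CC(CC[C@@H](C)O[Si](CC)(CC)CC)=NN(C)C | intermediate (not isolated)
28 | (4S,10R)-1-[(tert-butyldimethylsilyl)oxy]-7-(2,2-dimethylhydrazinylidene)-10-[(triethylsilyl)oxy]undecan-4-ol | CC(C)(C)[Si](C)(C)OCCC[C@@H](O)CCC(CC[C@@H](C)O[Si](CC)(CC)CC)=NN(C)C | intermediate
29 | (4R,10R)-1,4,10-trihydroxyundecan-7-one | OCCC[C@@H](O)CCC(=O)CC[C@@H](C)O | intermediate (not isolated)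
30 | 3-[(2R,5S,7R)-7-methyl-1,6-dioxaspiro[4.4]nonan-2-yl]propan-1-ol | OCCC[C@@H]1CC[C@]2(CC[C@@H](C)O2)O1 | intermediate
31 | 5-({3-[(2S,5S,7R)-7-methyl-1,6-dioxaspiro[4.4]nonan-2-yl]propyl}sulfanyl)-1-phenyl-1H-tetrazole | c1ccc(cc1)-n1nnnc1SCCC[C@@H]1CC[C@]2(CC[C@@H](C)O2)O1 | intermediate
32 | 5-({3-[(2S,5S,7R)-7-methyl-1,6-dioxaspiro[4.4]nonan-2-yl]propyl}sulfinyl)-1-phenyl-1H-tetrazole (both sulfur epimers) | c1ccc(cc1)-n1nnnc1S(=O)CCC[C@@H]1CC[C@]2(CC[C@@H](C)O2)O1 | intermediate (not isolated)
33 | 5-({3-[(2S,5S,7R)-7-methyl-1,6-dioxaspiro[4.4]nonan-2-yl]propyl}sulfonyl)-1-phenyl-1H-tetrazole | c1ccc(cc1)-n1nnnc1S(=O)(=O)CCC[C@@H]1CC[C@]2(CC[C@@H](C)O2)O1 | intermediate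
34 | potassium salt of 33 deprotonated at the carbon next to sulfur | c1ccc(cc1)-n1nnnc1S(=O)(=O)C([K])CC[C@@H]1CC[C@]2(CC[C@@H](C)O2)O1 | intermediate (not isolated)
35 | (3R)-5,7-dimethoxy-3-{(3E)-6-[(2R,5S,7R)-7-methyl-1,6-dioxaspiro[4.4]nonan-2-yl]hex-3-en-1-yl}isobenzofuran-1(3H)-one (E major, minor Z isomer carried along) | COc1cc(OC)c2c(c1)[C@@H](CC/C=C/CC[C@@H]1CC[C@]3(CC[C@@H](C)O3)O1)OC2=O | intermediate
36 | (3R)-5,7-dimethoxy-3-{6-[(2R,5S,7R)-7-methyl-1,6-dioxaspiro[4.4]nonan-2-yl]hexyl}isobenzofuran-1(3H)-one | COc1cc(OC)c2c(c1)[C@@H](CCCCCC[C@@H]1CC[C@]3(CC[C@@H](C)O3)O1)OC2=O | target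

**Step count**
Total: 18 steps. Longest linear sequence: 10 steps (steps 1–8, 17, 18). The other branch runs 9 steps (9–11, 13–18), with step 12 as a one-step side branch.

**Steps most likely to fail and their fallbacks**

Step 2 is the first risk: CuBr2 can also brominate the very electron-rich ring, and traces of the ortho-borylated isomer would be carried along. The fallback sets out from boronate 4, which is isolated instead of being treated with CuBr2. Oxidative hydrolysis (NaIO4, then 1 M aq HCl, THF/H2O) gives 3,5-dimethoxyphenylboronic acid F1. An acylative Suzuki–Miyaura coupling of this acid with acid chloride 6 (Pd(PPh3)4 as zerovalent palladium source, Cs2CO3, dry toluene, 100 °C) then gives ketone 8, where the route is rejoined; bromide 5 and Grignard reagent 7 are bypassed.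

Step 14 is the second risk: the spiro centre forms without kinetic control, so at best about half of the material is the wanted epimer per pass, and the two alcohols may not separate well. The fallback sets out from hydrazone 28 and moves the separation to a crystalline derivative. The acid treatment of step 14 is run without chromatography and gives alcohol 30 mixed with its spiro epimer 3-[(2R,5R,7R)-7-methyl-1,6-dioxaspiro[4.4]nonan-2-yl]propan-1-ol F2. Acylation of the mixture (4-nitrobenzoyl chloride, pyridine, DMAP, CH2Cl2) gives 3-[(2R,5S,7R)-7-methyl-1,6-dioxaspiro[4.4]nonan-2-yl]propyl 4-nitrobenzoate F3 and 3-[(2R,5R,7R)-7-methyl-1,6-dioxaspiro[4.4]nonan-2-yl]propyl 4-nitrobenzoate F4. These UV-active esters are separated by crystallisation or HPLC. Methanolysis of F3 (K2CO3, MeOH, rt) returns pure 30, where the route is rejoined. Ester F4 is re-equilibrated at the spiro centre (camphorsulfonic acid, CH2Cl2, rt) to a mixture of F3 and F4 and returned to the separation.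

Step 17 is the third risk: the sulfonyl carbanion may enolise the aldehyde or deprotonate the lactone at C3, eroding yield or the C3 configuration. The fallback sets out from alcohol 30 and from alkene 15 (held back before step 8) and avoids base at the coupling stage. Buffered Dess–Martin oxidation (NaHCO3, CH2Cl2) of 30 gives 3-[(2R,5S,7R)-7-methyl-1,6-dioxaspiro[4.4]nonan-2-yl]propanal F5. Wittig methylenation (Ph3PCH3Br, KOt-Bu, THF, 0 °C) converts it into (2R,5S,7R)-2-(but-3-en-1-yl)-7-methyl-1,6-dioxaspiro[4.4]nonane F6. Cross-metathesis of this alkene with 15 (3 equiv, recoverable) using second-generation Grubbs catalyst RuCl2(=CHPh)(H2IMes)(PCy3) in CH2Cl2 at 40 °C gives olefin 35 as an E/Z mixture, where the route is rejoined for step 18.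

**Further compounds**
F1 | step 2 | 3,5-dimethoxyphenylboronic acid | COc1cc(OC)cc(c1)B(O)O
F2 | step 14 | 3-[(2R,5R,7R)-7-methyl-1,6-dioxaspiro[4.4]nonan-2-yl]propan-1-ol | OCCC[C@@H]1CC[C@@]2(CC[C@@H](C)O2)O1
F3 | step 14 | 3-[(2R,5S,7R)-7-methyl-1,6-dioxaspiro[4.4]nonan-2-yl]propyl 4-nitrobenzoate | [O-][N+](=O)c1ccc(cc1)C(=O)OCCC[C@@H]1CC[C@]2(CC[C@@H](C)O2)O1
F4 | step 14 | 3-[(2R,5R,7R)-7-methyl-1,6-dioxaspiro[4.4]nonan-2-yl]propyl 4-nitrobenzoate | [O-][N+](=O)c1ccc(cc1)C(=O)OCCC[C@@H]1CC[C@@]2(CC[C@@H](C)O2)O1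
F5 | step 17 | 3-[(2R,5S,7R)-7-methyl-1,6-dioxaspiro[4.4]nonan-2-yl]propanal | O=CCC[C@@H]1CC[C@]2(CC[C@@H](C)O2)O1
F6 | step 17 | (2R,5S,7R)-2-(but-3-en-1-yl)-7-methyl-1,6-dioxaspiro[4.4]nonane | C=CCC[C@@H]1CC[C@]2(CC[C@@H](C)O2)O1
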